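(The readings were generated by integration from invented constants; the scatter is artificial.)

The time allowed was 15 min, so for epsilon I wanted a second time to set against it: how long the substrate takes to fall by a factor of e.

the same everywhere: substrate 26 mM

| charge | reagent | remark | time |
|---|---|---|---|
| dawn | 0.32 equiv | run made earlier |  |
| autumn | 2.5 equiv | run made earlier |  |
| eta | 2.00 equiv |  | 15 min |
| epsilon | 4.00 equiv |  | 15 min |
| alpha | 0.500 equiv |  | 15 min |

| run | time / min | bis adduct / % | first product / % | substrate / % |
|---|---|---|---|---|
| dawn | 2.00 | 1 | 10 | 87 |
| dawn | 4.00 | 2 | 23 | 79 |
| dawn | 6.00 | 3 | 17 | 83 |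
| dawn | 8.00 | 0 | 19 | 73 |
| autumn | 1.00 | 9 | 30 | 49 |
| autumn | 2.50 | 40 | 30 | 31 |
| autumn | 5.00 | 65 | 22 | 15 |
| autumn | 8.00 | 74 | 11 | 3 |

(standard deviation of a reading: 2 percentage points)



- which of these holds the largest part of the substrate at the end of eta (first product / substrate / bis adduct)
- which of these holds the largest part of the substrate at the end of epsilon (first product / substrate / bis adduct)
- which of these holds the largest part of the substrate at the end of alpha (first product / substrate / bis adduct)
- bis adduct at the end of epsilon, in percent of the substrate charged

The autumn run held 49% of its substrate at 1.00 min, which I read, with its scatter, as a clock of 1.40 min at 2.5 equiv. With reagent in excess a step behaves as pseudo-first-order, so I stretched that clock in inverse proportion to the reagent concentration. Each bis adduct takes two equivalents, so epsilon, charged with 4.00 equiv, keeps at least 2.00 equiv, and on this estimate its slowest clock is 1.75 min, shorter than the time allowed. That gave 8.56, the turns, meaning the time allowed divided by the slowest clock.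

As the zero of my scale I took two steps with equal rate constants, where N turns leave e^-N of substrate and make bis adduct one minus (one plus N) times e^-N. For epsilon that reckoning gave 99.8% bis adduct.

The forecast said 99% bis adduct for epsilon, a little lower than mine, on the ground that “reagent stays at or above 2 equiv”. It named bis adduct for eta, bis adduct for epsilon and substrate for alpha.

The flasks gave bis adduct for eta, bis adduct for epsilon and substrate for alpha, with 98.7% bis adduct in epsilon, so the forecast held.

    reagent + first product → bis adduct (k = 0.197 M⁻¹ s⁻¹)
    substrate + reagent → first product (k = 0.178 M⁻¹ s⁻¹)
    substrate + first product → side product (k = 0.0144 M⁻¹ s⁻¹)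

Epsilon ended with 50.5% of its reagent and 0.00834% of its substrate, which reads as 9.39 turns against my 8.56. The neighbouring flask repeats epsilon at 6.5 mM of substrate with the same equivalents, so its charged reagent concentration is a quarter of epsilon's. On my reckoning its turns are 2.14, which gives 63.1% bis adduct. That flask ended with 5.2% of its substrate, or 2.96 turns, and 80.5% bis adduct.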